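(The runs are simulated for substances that don't exist, noise included.)

Target and side product are the two entries we can read in this flask, and Monday's run is the same flask followed so far.

| flask | solid substrate | remark | time |
|---|---|---|---|
| Monday's | 0.13 M | the very flask that is asked about, followed so far |  |
| flask | 0.13 M |  | 12 d |

- Monday's (time / h: target / %, side product / %): 3.00: 1, 0; 8.00: 0, 0; 15.0: 2, 4; 25.0: 8, 3; 30.0: 14, 5

(standard deviation of a reading: 1.5 percentage points)

- solid, in amounts per volume of the solution: solid substrate
- the earlier runs were read with a standard deviation of 1.5 percentage points
- at the start none of the solid substrate is in solution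

- share of target in target plus side product at 10 h
- share of target in target plus side product at 12 d
- which of target and side product there is more of at 12 d

We keep a ledger of the solid substrate, the limiting reagent, in percent of its charge, at the last reading, 30.0 h:

  target: 14%
  side product: 5%
  booked sum: 19.0%
  81.0% is the open balance O, the part of the charge booked to neither product

O stands at 4.26 times the booked sum, so the booked entries are the correction and the share at 12 d turns mainly on where O goes. Our own reckoning keeps target at its reading and closes the books on the two products:

  O wholly to side product: share 14.0%
  O wholly to target: share 95.0%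

This is a range, not a number. Both readings at 8.00 h are 0%, against a scatter of 1.5 percentage points, so we read no share near 10 h.

The forecast gives 47% at 10 h, 85% at 12 d, and target in the lead: “If the acceleration persists, the target takes most of the remaining substrate”. Its end share lies inside our range, but it chooses a place there and our ledger does not.

The flask gives 90.2% at 10 h and 21.5% at 12 d, with side product ahead, 45.5% against 12.5% of target.

    intermediate B ⇌ intermediate C (K = 1.20, k = 1.10 × 10⁻⁴ s⁻¹)
    intermediate A → target (k = 8.50 × 10⁻⁶ s⁻¹)
    intermediate A → intermediate B (k = 3.40 × 10⁻⁵ s⁻¹)
    solid substrate ⇌ starting material, rate k4*(cs4 - [starting material]) while solid is left; crystals form when [starting material] > cs4 (solubility = 17.0 mM, k = 3.60 × 10⁻⁴ s⁻¹)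
    starting material → intermediate A (k = 7.10 × 10⁻⁵ s⁻¹)
    target ⇌ isomer of the product (K = 3.40, k = 8.20 × 10⁻⁶ s⁻¹)
    intermediate C → side product (k = 6.00 × 10⁻⁶ s⁻¹)
    intermediate C → target (k = 4.50 × 10⁻⁶ s⁻¹)

In this flask target and side product stand level at 19.1% each after 2.29 d. After Monday's last reading side product gains 40 points, half of O, while isomer of the product ends at 41.6%. The neighbour flask, charged with 0.052 M, ends with side product at 45.5% and target at 12.4% of its own charge, so its own O at 12.0 d is 42.1%, of which isomer of the product holds 41.7%, and its share is 21.4%.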